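**Strategy.** The cyclopentane (ring B) is cut at both ends of its CH2–CH2 unit, which is supplied by acetylene as a cis-vinylene linchpin. In one flask a 2-methylpropenylcuprate carbocuprates acetylene (bond from the isopropyl-bearing CH to the first CH2) and the resulting (Z)-dienylcuprate adds to the exocyclic β-carbon of a nopinylidene-1,3-dione (bond from the second CH2 to pinane C-2). The step exploits that this spiro carbon is β to both carbonyls of the cyclohexenedione (ring A) and is attacked anti to the gem-dimethyl bridge. A Conia-ene closure then forms the second spiro centre and the isopropyl group; hydrogenation completes ring B.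

Key step: step 5

Assumption: (1R,5R)-(+)-β-pinene, which has the bridgehead configuration of the target's pinane unit, is taken as commercially available; compound 7 is used as an E/Z mixture because both isomers give the same enolate.

**Step 1**
Reactants: 1 1-(2,6-dihydroxy-4-methoxyphenyl)ethan-1-one
Product: 2 2-acetyl-3-hydroxy-5-methoxy-4,6,6-trimethylcyclohexa-2,4-dien-1-one
Conditions: MeI (3.5 equiv), NaOMe (4 equiv), MeOH, 0 °C to rt; then 1 M HCl
Reagents that add atoms: iodomethane, CI
Why: Base-mediated exhaustive C-methylation of an acylphloroglucinol (alkylative dearomatisation) should methylate the two free ring CH positions three times, the acetyl group blocking the third position and the aryl methyl ether, which cannot become a carbonyl, stopping the sequence and ending as the enol ether between the CMe2 and CMe carbons; no stereocenter is formed.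

**Step 2**
Reactants: 2 2-acetyl-3-hydroxy-5-methoxy-4,6,6-trimethylcyclohexa-2,4-dien-1-one
Product: 3 5-methoxy-4,6,6-trimethylcyclohex-4-ene-1,3-dione
Conditions: 2 M NaOH (aq), 1,4-dioxane, 90 °C; then HCl to pH 4
Reagents that add atoms: none
Why: Retro-Claisen cleavage of the exocyclic acetyl group of the β-triketone by hydroxide should free C-2, while the ring, an enolate under these conditions, keeps its hindered vinylogous methyl ester; no stereocenter is formed.

**Step 3**
Reactants: 4 (1R,5R)-(+)-β-pinene
Product: 6 (1S,5R)-(−)-nopinone, via β-pinene ozonide 5 (not isolated)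
Conditions: O3, CH2Cl2, −78 °C; then PPh3, rt
Reagents that add atoms: ozone, [O-][O+]=O
Why: Ozonolysis (Criegee mechanism) with reductive work-up should remove the exocyclic methylene carbon as formaldehyde and leave both bridgehead stereocenters untouched.

**Step 4**
Reactants: 3 5-methoxy-4,6,6-trimethylcyclohex-4-ene-1,3-dione; 6 (1S,5R)-(−)-nopinone
Product: 7 2-[(1S,5R)-6,6-dimethylbicyclo[3.1.1]heptan-2-ylidene]-5-methoxy-4,6,6-trimethylcyclohex-4-ene-1,3-dione (E/Z mixture)
Conditions: TiCl4 (2.2 equiv), pyridine (4.5 equiv), THF, 0 °C to rt
Reagents that add atoms: none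
Why: Knoevenagel condensation under TiCl4/pyridine (Lehnert conditions), in which the titanium enolate of the 1,3-dione adds to the activated ketone and the tertiary titanium alkoxide is eliminated, should give the tetrasubstituted alkylidene dione; its alkene geometry is of no consequence and no stereocenter is formed.

**Step 5**
Reactants: 7 nopinylidene dione; 8 1-bromo-2-methylprop-1-ene; 9 acetylene
Product: 13 3-hydroxy-2-[(1S,2R,5R)-6,6-dimethyl-2-[(1Z)-4-methylpenta-1,3-dien-1-yl]bicyclo[3.1.1]heptan-2-yl]-5-methoxy-4,6,6-trimethylcyclohexa-2,4-dien-1-one, via isobutenyllithium 10 (not isolated), via lithium diisobutenylcuprate 11 (not isolated), via lithium bis(Z-dienyl)cuprate 12 (not isolated)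
Conditions: 8, Li wire, Et2O, 0 °C; CuBr·SMe2 (0.5 equiv per Li reagent), Et2O/SMe2, −40 °C; HC≡CH (2.1 equiv per Cu, metered), −30 to −10 °C; then 7, THF, −78 to −20 °C; aq NH4Cl
Reagents that add atoms: none
Why: Halogen–lithium exchange with lithium metal and transmetalation give cuprate 11, which adds syn across acetylene (Normant–Alexakis carbocupration), forming the bond between the future isopropyl-bearing carbon and the first ring B CH2 and delivering the (Z)-dienylcuprate 12. This cuprate then undergoes 1,4-addition to the doubly activated tetrasubstituted alkene of 7, forming the bond between the second ring B CH2 and pinane C-2 and giving the dione enolate, which is protonated on work-up. The closest known reactions are conjugate additions of acetylene-derived (Z)-alkenylcuprates to alkylidene malonates and enones, and cuprate additions to verbenone that create a quaternary carbon next to the pinane bridgehead. No ring is closed here; the (Z)-alkene from the syn addition is what later holds the two ends of ring B within bonding distance. The new quaternary stereocenter at pinane C-2 is controlled by the bicycle, since the cuprate should approach the exocyclic carbon from the face of the methylene bridge, anti to the gem-dimethyl bridge, so that the dione carbon ends syn to that bridge as in the target. The step needs 1,4-addition to win over γ-deprotonation of 7 and needs a single acetylene insertion, which the high electrophilicity of the alkylidene-1,3-dione, the low basicity of the cuprate and the metered acetylene at low temperature should secure.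

**Step 6**
Reactants: 13 dienyl dione (enol form)
Product: 14 4',5'-didehydro derivative of the target (cis-disubstituted alkene in ring B, all five stereocenters arranged as in the target)
Conditions: o-dichlorobenzene (0.02 M), BHT (5 mol %), 200 °C, sealed tube
Reagents that add atoms: none
Why: In a thermal Conia-ene reaction the enol OH on C-3 of ring A (the carbonyl conjugated to the enol ether, not the one flanked by CMe2) should transfer its hydrogen to the dimethyl-substituted alkene terminus while C-2 bonds to the adjacent alkene carbon through a six-membered array (exo closure of ring B), which makes the isopropyl group and places it cis to that carbonyl across the new spiro centre; the array should lie on the face of the nascent ring that carries the pinane C-3 methylene, away from the bridgehead and its gem-dimethyl bridge.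

**Step 7**
Reactants: 14 spiro cyclopentene
Product: 15 CNP0307059.1 (target)
Conditions: H2 (1 atm), Pd/C (10 %), EtOAc, rt
Reagents that add atoms: none
Why: Heterogeneous catalytic hydrogenation should reduce the cis-disubstituted cyclopentene, while the tetrasubstituted enol ether alkene of ring A and the ketones are inert under these conditions; no stereocenter is formed or touched.

**Compound list**
1 | 1-(2,6-dihydroxy-4-methoxyphenyl)ethan-1-one | CC(=O)c1c(O)cc(OC)cc1O | starting material
2 | 2-acetyl-3-hydroxy-5-methoxy-4,6,6-trimethylcyclohexa-2,4-dien-1-one | COC1=C(C)C(O)=C(C(C)=O)C(=O)C1(C)C | intermediate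
3 | 5-methoxy-4,6,6-trimethylcyclohex-4-ene-1,3-dione (drawn as the diketone, present largely as its enol) | COC1=C(C)C(=O)CC(=O)C1(C)C | intermediate
4 | (1R,5R)-(+)-β-pinene, (1R,5R)-6,6-dimethyl-2-methylidenebicyclo[3.1.1]heptane | C=C1CC[C@@H]2C[C@H]1C2(C)C | starting material
5 | ozonide of 4, spiro-1,2,4-trioxolane at pinane C-2 (mixture at the spiro carbon) | C1OC2(CC[C@@H]3C[C@H]2C3(C)C)OO1 | intermediate
6 | (1S,5R)-(−)-nopinone, (1S,5R)-6,6-dimethylbicyclo[3.1.1]heptan-2-one | O=C1CC[C@@H]2C[C@H]1C2(C)C | intermediate
7 | 2-[(1S,5R)-6,6-dimethylbicyclo[3.1.1]heptan-2-ylidene]-5-methoxy-4,6,6-trimethylcyclohex-4-ene-1,3-dione (E/Z mixture) | COC1=C(C)C(=O)C(=C2CC[C@@H]3C[C@H]2C3(C)C)C(=O)C1(C)C | intermediate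
8 | 1-bromo-2-methylprop-1-ene | CC(C)=CBr | starting material
9 | acetylene | C#C | starting material
10 | (2-methylprop-1-en-1-yl)lithium | [Li]C=C(C)C | intermediate
11 | lithium bis(2-methylprop-1-en-1-yl)cuprate, LiCu(CH=CMe2)2 | [Li+].CC(C)=C[Cu-]C=C(C)C | intermediate
12 | lithium bis[(1Z)-4-methylpenta-1,3-dien-1-yl]cuprate | [Li+].CC(C)=C/C=C\[Cu-]/C=C\C=C(C)C | intermediate
13 | 3-hydroxy-2-[(1S,2R,5R)-6,6-dimethyl-2-[(1Z)-4-methylpenta-1,3-dien-1-yl]bicyclo[3.1.1]heptan-2-yl]-5-methoxy-4,6,6-trimethylcyclohexa-2,4-dien-1-one (dienyl group anti, dione ring syn to the gem-dimethyl bridge) | COC1=C(C)C(O)=C(C(=O)C1(C)C)[C@@]1(/C=C\C=C(C)C)CC[C@@H]2C[C@H]1C2(C)C | intermediate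
14 | 4',5'-didehydro derivative of the target: dispiro compound with a cis C=C in ring B, isopropyl cis to the ring A carbonyl that is conjugated to the enol ether, that carbonyl on the ring B face of the pinane C-3 methylene | COC1=C(C)C(=O)[C@@]2(C(=O)C1(C)C)[C@@H](C(C)C)C=C[C@@]21CC[C@@H]2C[C@H]1C2(C)C | intermediate
15 | CNP0307059.1, (1S,2R,2'R,3'R,5R)-4''-methoxy-3'',5'',5'',6,6-pentamethyl-3'-(propan-2-yl)dispiro[bicyclo[3.1.1]heptane-2,1'-cyclopentane-2',1''-cyclohexan]-3''-ene-2'',6''-dione | COC1=C(C)C(=O)[C@@]2(C(=O)C1(C)C)[C@@H](C(C)C)CC[C@@]21CC[C@@H]2C[C@H]1C2(C)C | target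

**Total steps:** 7. **Longest linear sequence:** 6 steps (steps 1, 2, 4, 5, 6, 7).

**Steps most likely to fail**

1. Step 5. The cuprate may deprotonate 7 at the γ-position instead of adding, or the hindered dienyl ligand may not transfer to the tetrasubstituted acceptor, or acetylene may insert more than once. In that case the two bonds are made one after the other with a much less basic alkynyl nucleophile. The fallback sets out from 7: conjugate alkynylation with Et2AlC≡CSiMe3 (from ethynyltrimethylsilane, n-BuLi and Et2AlCl; Et2O/toluene, 0 °C to rt) should give the silylalkyne adduct F1, again by attack anti to the gem-dimethyl bridge. One-pot desilylative Sonogashira coupling of F1 with bromide 8 (PdCl2(PPh3)2, CuI, CsF, DMF, 50 °C) should give the enyne F2. Semihydrogenation of F2 (H2, Pd/CaCO3 poisoned with Pb(OAc)2, quinoline, EtOAc) returns to the route at 13.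

2. Step 4. The condensation may stop or revert at the hindered tertiary aldol stage, and the product may deconjugate to the 2-alkenyl enol under the Lewis acidic conditions. The tetrasubstituted alkene is then made by twofold extrusion (Barton–Kellogg type) under neutral conditions. The fallback sets out from 2 and 6: deacylative diazo transfer to 2 (4-acetamidobenzenesulfonyl azide, Et3N, MeCN, rt) should give the 2-diazo-1,3-dione F3. Ketone 6 with (Me3Si)2S and catalytic Me3SiOTf (MeCN, rt) should give the thione F4. Rh2(OAc)4 (benzene, 80 °C) should convert F3 in the presence of F4, via the thiocarbonyl ylide, into the spiro thiirane F5, which PPh3 desulfurises in the same flask, returning to the route at 7.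

3. Step 6. A [1,5]-hydrogen shift within the (Z)-diene or acid-promoted O-cyclisation may compete at the temperature the ene reaction needs, and facial selectivity at the spiro centre may be poor. Ring B is then closed by an oxidative radical cyclisation at 50 °C. The fallback sets out from 13: Mn(OAc)3·2H2O (2.2 equiv) and Cu(OAc)2 (0.2 equiv) in AcOH should generate the dione radical, which cyclises in exo mode onto the proximal carbon of the trisubstituted alkene; oxidation of the tertiary radical gives the isopropenyl spirocyclopentene F6. Hydrogenation under the conditions of step 7 reduces both new alkenes and returns to the route at 15.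

**Further compounds**
F1 | step 5 | 3-hydroxy-2-[(1S,5R)-6,6-dimethyl-2-[(trimethylsilyl)ethynyl]bicyclo[3.1.1]heptan-2-yl]-5-methoxy-4,6,6-trimethylcyclohexa-2,4-dien-1-one (alkynyl group anti to the gem-dimethyl bridge) | COC1=C(C)C(O)=C(C(=O)C1(C)C)[C@@]1(C#C[Si](C)(C)C)CC[C@@H]2C[C@H]1C2(C)C
F2 | step 5 | 3-hydroxy-2-[(1S,5R)-6,6-dimethyl-2-(4-methylpent-3-en-1-yn-1-yl)bicyclo[3.1.1]heptan-2-yl]-5-methoxy-4,6,6-trimethylcyclohexa-2,4-dien-1-one | COC1=C(C)C(O)=C(C(=O)C1(C)C)[C@@]1(C#CC=C(C)C)CC[C@@H]2C[C@H]1C2(C)C
F3 | step 4 | 2-diazo-5-methoxy-4,6,6-trimethylcyclohex-4-ene-1,3-dione | COC1=C(C)C(=O)C(=[N+]=[N-])C(=O)C1(C)C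
F4 | step 4 | (1S,5R)-6,6-dimethylbicyclo[3.1.1]heptane-2-thione | S=C1CC[C@@H]2C[C@H]1C2(C)C
F5 | step 4 | spiro thiirane joining C-2 of the ring A dione and pinane C-2 (mixture at the two thiirane carbons) | COC1=C(C)C(=O)C2(SC23CC[C@@H]4C[C@H]3C4(C)C)C(=O)C1(C)C
F6 | step 6 | isopropenyl analogue of 14 (prop-1-en-2-yl in place of isopropyl, stereocenters arranged as in the target) | COC1=C(C)C(=O)[C@@]2(C(=O)C1(C)C)[C@@H](C(C)=C)C=C[C@@]21CC[C@@H]2C[C@H]1C2(C)C
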